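The route cuts the C4=C5 bond of the nine-membered oxacycle (ring O–C3–C4–C5–C6–C7–C8–C9–C10, germacrane numbering) back to a ten-membered cyclic sulfone with sulfur between C4 and C5. A Ramberg–Bäcklund reaction of the derived α-chloro sulfone expels SO2, contracts the ring by one atom and forms the strained (4Z)-trisubstituted olefin of the furanone dienone in one operation. The step exploits the furanone-acidified C4–H and the C4=C5 olefin itself. Its precursor is a furanone-bridged macrocyclic sulfone, closed by thiolate alkylation, that already holds the trans-lactone, C8–O and C10 centres (from lactic acid, an Evans aldol and a CBS reduction).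

Key step: step 18

Remarks on the chemistry:
- Germacrane numbering of the target is used for all intermediates: C1–C3 are the furanone C=O, CH and O-bearing sp2 carbon; C4 carries CH3 (C15); C6 is the lactone carbinol; C8 the ester carbinol; C10 the quaternary O-bearing carbon (CH3 = C14); C11–C13 are the lactone α-carbon, carbonyl and exocyclic CH2.
- Lithium enolates, acetylides and other conjugate bases formed in situ are treated as activated forms of the numbered compounds.
- C4 becomes sp2 in step 18; a single C4 epimer is carried from (S)-but-3-yn-2-ol only so that intermediates are single diastereomers.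

Step 1
Reactants: 1 (S)-lactic acid; 2 pivalaldehyde
Product: 3 (2S,5S)-2-tert-butyl-5-methyl-1,3-dioxolan-4-one
Conditions: p-TsOH·H2O (cat.), H2SO4 (cat.), pentane, reflux (Dean–Stark); crystallisation at −78 °C
Reagents that add atoms: none
Why: Acid-catalysed acetalisation of the α-hydroxy acid (first stage of self-regeneration of stereocentres); the cis acetal is thermodynamically favoured and crystallises, so the acetal centre (2S) is set relative to the lactate centre by equilibration.

Step 2
Reactants: 3 (2S,5S)-2-tert-butyl-5-methyl-1,3-dioxolan-4-one; 4 allyl bromide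
Product: 5 (2S,5R)-5-allyl-2-tert-butyl-5-methyl-1,3-dioxolan-4-one
Conditions: LiN(iPr)2, THF, −78 °C; then 4, −78 → −30 °C
Reagents that add atoms: none
Why: Alkylation of the dioxolanone lithium enolate occurs anti to the tert-butyl group, so allyl takes the place of the former hydrogen and the quaternary centre (future C10, R) is set by the acetal centre (self-regeneration of stereocentres).

Step 3
Reactants: 6 (S)-but-3-yn-2-ol
Product: 7 (S)-tert-butyl(but-3-yn-2-yloxy)dimethylsilane
Conditions: TBSCl, imidazole, DMF, 23 °C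
Reagents that add atoms: tert-butyldimethylsilyl chloride, CC(C)(C)[Si](C)(C)Cl
Why: Standard silyl ether formation; the carbinol centre (future C4) is untouched.

Step 4
Reactants: 5 (2S,5R)-5-allyl-2-tert-butyl-5-methyl-1,3-dioxolan-4-one; 7 (S)-tert-butyl(but-3-yn-2-yloxy)dimethylsilane
Product: 8 (4R,8S)-8-[(tert-butyldimethylsilyl)oxy]-4-hydroxy-4-methylnon-1-en-6-yn-5-one
Conditions: 7, n-BuLi, THF, −78 °C; then 5, −78 °C; AcOH quench at −78 °C, then 23 °C
Reagents that add atoms: none
Why: Single addition of the alkynyllithium to the acylal-type lactone carbonyl gives a tetrahedral lithium alkoxide that should survive at −78 °C and on protonation collapse with loss of pivalaldehyde to the α-hydroxy ynone (ynone synthesis by acetylide addition to a lactone); no stereocentre is touched.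

Step 5
Reactants: 8 (4R,8S)-8-[(tert-butyldimethylsilyl)oxy]-4-hydroxy-4-methylnon-1-en-6-yn-5-one
Product: 9 (2R)-2-allyl-5-[(1S)-1-(tert-butyldimethylsilyloxy)ethyl]-2-methylfuran-3(2H)-one
Conditions: Et2NH, EtOH, 23 °C; then aq. AcOH
Reagents that add atoms: none
Why: Amine-mediated 5-endo-dig oxa-Michael cyclisation of the α-hydroxy ynone (via the β-enaminone) is the classical entry to 2,2-disubstituted 3(2H)-furanones; C10 is retained.

Step 6
Reactants: 9 (2R)-2-allyl-5-[(1S)-1-(tert-butyldimethylsilyloxy)ethyl]-2-methylfuran-3(2H)-one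
Product: 10 {(2R)-5-[(1S)-1-(tert-butyldimethylsilyloxy)ethyl]-2-methyl-3-oxo-2,3-dihydrofuran-2-yl}acetaldehyde
Conditions: OsO4 (cat.), NaIO4, 2,6-lutidine, dioxane/H2O, 23 °C
Reagents that add atoms: sodium periodate, [Na+].[O-]I(=O)(=O)=O (terminal oxidant; supplies the aldehyde oxygen via OsO4)
Why: Lemieux–Johnson oxidative cleavage; OsO4 should dihydroxylate the monosubstituted alkene much faster than the push-pull furanone alkene.

Step 7
Reactants: 11 4-tert-butoxy-4-oxobutanoic acid; 12 (S)-4-benzyl-1,3-oxazolidin-2-one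
Product: 14 tert-butyl 4-[(4S)-4-benzyl-2-oxo-1,3-oxazolidin-3-yl]-4-oxobutanoate, via pivalic mixed anhydride 13 (not isolated)
Conditions: t-BuCOCl, Et3N, THF, −20 °C; then 12, LiCl, 23 °C
Reagents that add atoms: pivaloyl chloride, CC(C)(C)C(Cl)=O (atoms kept in 13 only)
Why: N-Acylation of the oxazolidinone through the pivalic mixed anhydride with LiCl/Et3N is the standard preparation of Evans imides.

Step 8
Reactants: 10 furanone aldehyde; 14 succinoyl imide
Product: 15 syn-aldol adduct (4S,7S,8R,10R) with free 8-OH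
Conditions: 14, Bu2BOTf, Et3N, CH2Cl2, 0 °C; then 10, −78 → 0 °C; pH 7 buffer, MeOH, H2O2
Reagents that add atoms: none
Why: Evans syn aldol: the Z-boron enolate reacts through a chair Zimmerman–Traxler transition state on the face opposite the benzyl group, which should set C7 (S) and C8 (R) under auxiliary control, while the tert-butyl ester resists lactonisation onto the new hydroxyl.

Step 9
Reactants: 15 syn-aldol adduct
Product: 16 8-O-triisopropylsilyl ether of 15 (4S,7S,8R,10R)
Conditions: TIPSOTf, 2,6-lutidine, CH2Cl2, 0 °C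
Reagents that add atoms: triisopropylsilyl triflate, CC(C)[Si](C(C)C)(C(C)C)OS(=O)(=O)C(F)(F)F
Why: Silylation with the silyl triflate protects the hindered C8 hydroxyl as an acid-resistant ether, which differentiates it from the later C6 hydroxyl.

Step 10
Reactants: 16 TIPS ether
Product: 17 C6 carboxylic acid (4S,7S,8R,10R)
Conditions: LiOH, H2O2, THF/H2O, 0 °C; Na2SO3; HCl to pH 3
Reagents that add atoms: hydrogen peroxide, OO (as LiOOH; supplies the carboxyl OH oxygen)
Why: LiOOH cleaves the exocyclic imide carbonyl selectively (standard auxiliary removal), leaving the tert-butyl ester, both silyl ethers and the α-centre C7 intact.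

Step 11
Reactants: 17 C6 carboxylic acid
Product: 20 bromomethyl ketone (4S,7S,8R,10R), via mixed carbonic anhydride 18 (not isolated), via diazoketone 19 (not isolated)
Conditions: i-BuOCOCl, N-methylmorpholine, THF, −20 °C; CH2N2, Et2O, 0 °C; then 48% aq. HBr, 0 °C
Reagents that add atoms: isobutyl chloroformate, CC(C)COC(Cl)=O (atoms kept in 18 only); diazomethane, C=[N+]=[N-]; hydrogen bromide, Br
Why: Arndt–Eistert-type acylation of diazomethane by the mixed carbonic anhydride gives the diazoketone, which HBr converts to the bromomethyl ketone (diazoketone hydrohalogenation) under non-basic conditions that should not epimerise C7.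

Step 12
Reactants: 20 bromomethyl ketone
Product: 21 bromohydrin (4S,6R,7R,8R,10R)
Conditions: (R)-2-methyl-CBS-oxazaborolidine (0.2 equiv), BH3·SMe2, THF, −20 °C; MeOH
Reagents that add atoms: none
Why: Corey–Bakshi–Shibata reduction: the (R)-oxazaborolidine should deliver hydride under catalyst control (branched C7 side as the large group, CH2Br as the small one) to set C6 (R), and the furanone vinylogous ester is reduced far more slowly.

Step 13
Reactants: 21 bromohydrin
Product: 22 bromo lactone alcohol (4S,6R,7R,8R,10R)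
Conditions: TFA/CH2Cl2/H2O, 0 → 23 °C
Reagents that add atoms: none
Why: Acidolysis removes the tert-butyl ester and the TBS ether, and the γ-hydroxy acid lactonises (5-exo-trig) to the trans-lactone already defined by C6 and C7, while the TIPS ether should persist.

Step 14
Reactants: 22 bromo lactone alcohol
Product: 23 C4 thioacetate (4R,6R,7R,8R,10R)
Conditions: PPh3, DIAD, AcSH, THF, 0 °C
Reagents that add atoms: thioacetic acid, CC(=O)S
Why: Mitsunobu reaction with thioacetic acid converts the activated secondary alcohol into the thioacetate with inversion at C4 (a centre that is destroyed later).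

Step 15
Reactants: 23 C4 thioacetate
Product: 25 macrocyclic sulfide (4R,6R,7R,8R,10R), via thiol 24 (not isolated)
Conditions: K2CO3, degassed MeOH/THF, 1 mM, 0 → 23 °C
Reagents that add atoms: none
Why: Methanolysis frees thiol 24, whose soft thiolate should close the ten-membered thia-oxacycle by intramolecular SN2 displacement of the primary bromide under high dilution (macrocyclic thioetherification); no stereocentre is affected.

Step 16
Reactants: 25 macrocyclic sulfide
Product: 26 macrocyclic sulfone (4R,6R,7R,8R,10R)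
Conditions: mCPBA (2.2 equiv), NaHCO3, CH2Cl2, 0 °C
Reagents that add atoms: mCPBA, OOC(=O)c1cccc(Cl)c1
Why: Peracid oxidation of the sulfide to the sulfone; the electron-poor furanone and the lactone should be inert under buffered conditions.

Step 17
Reactants: 26 macrocyclic sulfone
Product: 27 α-chloro sulfone (6R,7R,8R,10R; chlorine at C4)
Conditions: LiN(SiMe3)2 (1.05 equiv), THF, −78 °C; then C2Cl6
Reagents that add atoms: hexachloroethane, ClC(Cl)(Cl)C(Cl)(Cl)Cl
Why: C4–H, flanked by the sulfone and vinylogous to the furanone carbonyl, is by far the most acidic site, so one equivalent of base and C2Cl6 should chlorinate only there (electrophilic α-halogenation of a sulfonyl carbanion); the C4 configuration is irrelevant.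

Step 18
Reactants: 27 α-chloro sulfone
Product: 29 (4Z)-diene lactone (6S,7R,8R,10R) with the nine-membered oxacycle, via episulfone 28 (not isolated)
Conditions: KOtBu (3 equiv), THF, −78 → 0 °C; AcOH quench
Reagents that add atoms: none
Why: Excess KOtBu first enolises the lactone (C11) and then removes a C5–H of the α-chloro sulfone; the C5 carbanion displaces chloride at C4 in a 1,3-elimination to give the cis-fused episulfone 28, which loses SO2 stereospecifically to leave the C4=C5 double bond. The closest known reaction type is the Ramberg–Bäcklund ring contraction of macrocyclic α-halo sulfones, as used for strained medium-ring and cyclophane olefins. The only ring closed is the transient thiirane 1,1-dioxide (3-exo-tet); the nine-membered oxacycle arises from the ten-membered thia-oxacycle (S, C5–C10, O, C3, C4) by loss of the sulfur atom, which completes the ten-membered carbocycle at the same time. No stereocentre is created: the Z geometry is enforced because only a cis-fused episulfone and a cis olefin fit the medium ring, and C6, C7, C8 and C10 are untouched. The step needs the 1,3-elimination to outrun β-elimination of the C6 lactone oxygen from the C5 carbanion; prior enolisation of the lactone makes that oxygen a poor leaving group, the chloride sits on a tertiary furanone-activated carbon, and no electrophilic halogen source is present that could halogenate the lactone enolate.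

Step 19
Reactants: 29 (4Z)-diene lactone
Product: 32 α-methylene lactone TIPS ether (4Z,6S,7R,8R,10R), via Mannich base 30 (not isolated), via trimethylammonium iodide 31 (not isolated)
Conditions: LiN(SiMe3)2, THF, −78 °C; CH2=NMe2+ I−, −78 → 0 °C; then MeI, MeOH, 23 °C; then aq. NaHCO3/CH2Cl2
Reagents that add atoms: Eschenmoser's salt, C=[N+](C)C.[I-]; iodomethane, CI (atoms kept in 31 only)
Why: Kinetic lactone enolate formation and Mannich reaction with Eschenmoser's salt, followed by quaternisation and E1cB elimination, is the standard α-methylenation of γ-lactones; no stereocentre remains at C11.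

Step 20
Reactants: 32 α-methylene lactone TIPS ether
Product: 33 8-hydroxy α-methylene lactone (4Z,6S,7S,8R,10R)
Conditions: HF·pyridine, pyridine/THF, 0 → 23 °C
Reagents that add atoms: none
Why: Fluoride-mediated desilylation under buffered acidic conditions that the α-methylene lactone and the dienone should tolerate.

Step 21
Reactants: 34 tert-butyl acrylate; 35 acetaldehyde
Product: 36 tert-butyl 3-hydroxy-2-methylidenebutanoate (racemic)
Conditions: DABCO (cat.), neat, 23 °C
Reagents that add atoms: none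
Why: Morita–Baylis–Hillman reaction of the acrylate with acetaldehyde; the racemic carbinol centre is removed in the next step.

Step 22
Reactants: 36 tert-butyl 3-hydroxy-2-methylidenebutanoate
Product: 38 tert-butyl (2E)-2-(acetoxymethyl)but-2-enoate, via secondary acetate 37 (not isolated)
Conditions: Ac2O, Et3N, DMAP (cat.), CH2Cl2, 0 °C; then DABCO (cat.), THF, 65 °C
Reagents that add atoms: acetic anhydride, CC(=O)OC(C)=O
Why: Acetylation followed by DABCO-catalysed SN2'–SN2' allylic transposition of the Baylis–Hillman acetate should give the thermodynamically preferred primary acetate with the (E)-trisubstituted olefin.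

Step 23
Reactants: 38 tert-butyl (2E)-2-(acetoxymethyl)but-2-enoate
Product: 39 (2E)-2-(acetoxymethyl)but-2-enoic acid
Conditions: TFA, CH2Cl2, 0 → 23 °C
Reagents that add atoms: none
Why: Acidolysis of the tert-butyl ester with loss of isobutene; the primary acetate is stable to TFA.

Step 24
Reactants: 33 8-hydroxy α-methylene lactone; 39 (2E)-2-(acetoxymethyl)but-2-enoic acid
Product: 41 target CNP0176571.1, via mixed trichlorobenzoic anhydride 40 (not isolated)
Conditions: 39, 2,4,6-Cl3C6H2COCl, Et3N, toluene, 23 °C; then 33, DMAP, 23 °C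
Reagents that add atoms: 2,4,6-trichlorobenzoyl chloride, O=C(Cl)c1c(Cl)cc(Cl)cc1Cl (atoms kept in 40 only)
Why: Yamaguchi esterification acylates the hindered C8 alcohol through the mixed anhydride and the acyl-pyridinium without touching the stereocentres or the (E)-olefin of the acyl group.

Compound list
1 | (S)-lactic acid | C[C@H](O)C(=O)O | starting material
2 | pivalaldehyde (2,2-dimethylpropanal) | CC(C)(C)C=O | starting material
3 | (2S,5S)-2-tert-butyl-5-methyl-1,3-dioxolan-4-one (cis) | C[C@@H]1O[C@H](C(C)(C)C)OC1=O | intermediate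
4 | allyl bromide | C=CCBr | starting material
5 | (2S,5R)-2-tert-butyl-5-methyl-5-(prop-2-en-1-yl)-1,3-dioxolan-4-one | C=CC[C@@]1(C)O[C@H](C(C)(C)C)OC1=O | intermediate
6 | (S)-but-3-yn-2-ol | C#C[C@H](C)O | starting material
7 | (S)-tert-butyl(but-3-yn-2-yloxy)dimethylsilane | C#C[C@H](C)O[Si](C)(C)C(C)(C)C | intermediate
8 | (4R,8S)-8-[(tert-butyldimethylsilyl)oxy]-4-hydroxy-4-methylnon-1-en-6-yn-5-one | C=CC[C@@](C)(O)C(=O)C#C[C@H](C)O[Si](C)(C)C(C)(C)C | intermediate
9 | (2R)-5-[(1S)-1-{[tert-butyl(dimethyl)silyl]oxy}ethyl]-2-methyl-2-(prop-2-en-1-yl)furan-3(2H)-one | C=CC[C@@]1(C)OC(=CC1=O)[C@H](C)O[Si](C)(C)C(C)(C)C | intermediate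
10 | {(2R)-5-[(1S)-1-{[tert-butyl(dimethyl)silyl]oxy}ethyl]-2-methyl-3-oxo-2,3-dihydrofuran-2-yl}acetaldehyde | O=CC[C@@]1(C)OC(=CC1=O)[C@H](C)O[Si](C)(C)C(C)(C)C | intermediate
11 | 4-tert-butoxy-4-oxobutanoic acid (mono-tert-butyl succinate) | CC(C)(C)OC(=O)CCC(=O)O | starting material
12 | (S)-4-benzyl-1,3-oxazolidin-2-one | O=C1N[C@@H](Cc2ccccc2)CO1 | starting material
13 | 4-tert-butoxy-4-oxobutanoic pivalic anhydride | CC(C)(C)OC(=O)CCC(=O)OC(=O)C(C)(C)C | intermediate (not isolated)
14 | tert-butyl 4-[(4S)-4-benzyl-2-oxo-1,3-oxazolidin-3-yl]-4-oxobutanoate | CC(C)(C)OC(=O)CCC(=O)N1[C@@H](Cc2ccccc2)COC1=O | intermediate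
15 | tert-butyl (3S,4R)-3-{[(4S)-4-benzyl-2-oxo-1,3-oxazolidin-3-yl]carbonyl}-4-hydroxy-5-{(2R)-5-[(1S)-1-(tert-butyldimethylsilyloxy)ethyl]-2-methyl-3-oxo-2,3-dihydrofuran-2-yl}pentanoate (syn-aldol adduct; 4S,7S,8R,10R) | CC(C)(C)OC(=O)C[C@@H]([C@H](O)C[C@@]3(C)OC(=CC3=O)[C@H](C)O[Si](C)(C)C(C)(C)C)C(=O)N1[C@@H](Cc2ccccc2)COC1=O | intermediate
16 | 8-O-triisopropylsilyl ether of 15 (4S,7S,8R,10R) | CC(C)(C)OC(=O)C[C@@H]([C@H](O[Si](C(C)C)(C(C)C)C(C)C)C[C@@]3(C)OC(=CC3=O)[C@H](C)O[Si](C)(C)C(C)(C)C)C(=O)N1[C@@H](Cc2ccccc2)COC1=O | intermediate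
17 | (2S,3R)-2-(2-tert-butoxy-2-oxoethyl)-3-[(triisopropylsilyl)oxy]-4-{(2R)-5-[(1S)-1-(tert-butyldimethylsilyloxy)ethyl]-2-methyl-3-oxo-2,3-dihydrofuran-2-yl}butanoic acid (C6 acid) | CC(C)(C)OC(=O)C[C@@H]([C@H](O[Si](C(C)C)(C(C)C)C(C)C)C[C@@]3(C)OC(=CC3=O)[C@H](C)O[Si](C)(C)C(C)(C)C)C(=O)O | intermediate
18 | isobutyl carbonic mixed anhydride of 17 | CC(C)(C)OC(=O)C[C@@H]([C@H](O[Si](C(C)C)(C(C)C)C(C)C)C[C@@]3(C)OC(=CC3=O)[C@H](C)O[Si](C)(C)C(C)(C)C)C(=O)OC(=O)OCC(C)C | intermediate (not isolated)
19 | diazomethyl ketone at C6 (4S,7S,8R,10R) | CC(C)(C)OC(=O)C[C@@H]([C@H](O[Si](C(C)C)(C(C)C)C(C)C)C[C@@]3(C)OC(=CC3=O)[C@H](C)O[Si](C)(C)C(C)(C)C)C(=O)C=[N+]=[N-] | intermediate (not isolated)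
20 | bromomethyl ketone: tert-butyl (3S,4R)-3-(2-bromoacetyl)-4-[(triisopropylsilyl)oxy]-5-{(2R)-5-[(1S)-1-(tert-butyldimethylsilyloxy)ethyl]-2-methyl-3-oxo-2,3-dihydrofuran-2-yl}pentanoate | CC(C)(C)OC(=O)C[C@@H]([C@H](O[Si](C(C)C)(C(C)C)C(C)C)C[C@@]3(C)OC(=CC3=O)[C@H](C)O[Si](C)(C)C(C)(C)C)C(=O)CBr | intermediate
21 | bromohydrin: tert-butyl (3R,4R)-3-[(1R)-2-bromo-1-hydroxyethyl]-4-[(triisopropylsilyl)oxy]-5-{(2R)-5-[(1S)-1-(tert-butyldimethylsilyloxy)ethyl]-2-methyl-3-oxo-2,3-dihydrofuran-2-yl}pentanoate (4S,6R,7R,8R,10R) | CC(C)(C)OC(=O)C[C@@H]([C@H](O[Si](C(C)C)(C(C)C)C(C)C)C[C@@]3(C)OC(=CC3=O)[C@H](C)O[Si](C)(C)C(C)(C)C)[C@@H](O)CBr | intermediate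
22 | bromo lactone alcohol: (4R,5R)-5-(bromomethyl)-4-{(1R)-2-{(2R)-5-[(1S)-1-hydroxyethyl]-2-methyl-3-oxo-2,3-dihydrofuran-2-yl}-1-[(triisopropylsilyl)oxy]ethyl}dihydrofuran-2(3H)-one | BrC[C@@H]1OC(=O)C[C@H]1[C@H](O[Si](C(C)C)(C(C)C)C(C)C)C[C@@]2(C)OC(=CC2=O)[C@H](C)O | intermediate
23 | C4 thioacetate of 22 with inverted C4 (4R,6R,7R,8R,10R) | BrC[C@@H]1OC(=O)C[C@H]1[C@H](O[Si](C(C)C)(C(C)C)C(C)C)C[C@@]2(C)OC(=CC2=O)[C@@H](C)SC(C)=O | intermediate
24 | C4 thiol (4R,6R,7R,8R,10R) | BrC[C@@H]1OC(=O)C[C@H]1[C@H](O[Si](C(C)C)(C(C)C)C(C)C)C[C@@]2(C)OC(=CC2=O)[C@@H](C)S | intermediate (not isolated)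
25 | macrocyclic sulfide: furanone-bridged ten-membered thia-oxacycle with S between C4 and C5, trans-6,12-lactone, 8-OTIPS (4R,6R,7R,8R,10R) | C[C@H]1SC[C@@H]2OC(=O)C[C@H]2[C@H](O[Si](C(C)C)(C(C)C)C(C)C)C[C@@]3(C)OC1=CC3=O | intermediate
26 | macrocyclic sulfone (S,S-dioxide of 25; 4R,6R,7R,8R,10R) | C[C@H]1S(=O)(=O)C[C@@H]2OC(=O)C[C@H]2[C@H](O[Si](C(C)C)(C(C)C)C(C)C)C[C@@]3(C)OC1=CC3=O | intermediate
27 | 4-chloro sulfone (6R,7R,8R,10R; C4 configuration not specified) | CC1(Cl)S(=O)(=O)C[C@@H]2OC(=O)C[C@H]2[C@H](O[Si](C(C)C)(C(C)C)C(C)C)C[C@@]3(C)OC1=CC3=O | intermediate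
28 | cis-fused C4/C5 episulfone (thiirane 1,1-dioxide) | CC12C(S1(=O)=O)[C@@H]3OC(=O)C[C@H]3[C@H](O[Si](C(C)C)(C(C)C)C(C)C)C[C@@]4(C)OC2=CC4=O | intermediate (not isolated)
29 | (4Z)-diene lactone: 11,13-dihydro-8-O-TIPS core with the nine-membered oxacycle (6S,7R,8R,10R) | C1C(=O)O[C@H]2/C=C(/C)C3=CC(=O)[C@@](C)(C[C@@H](O[Si](C(C)C)(C(C)C)C(C)C)[C@H]12)O3 | intermediate
30 | 11-(dimethylaminomethyl) lactone (Mannich base; C11 configuration not specified) | CN(C)CC1C(=O)O[C@H]2/C=C(/C)C3=CC(=O)[C@@](C)(C[C@@H](O[Si](C(C)C)(C(C)C)C(C)C)[C@H]12)O3 | intermediate (not isolated)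
31 | 11-(trimethylammoniomethyl) lactone iodide | C[N+](C)(C)CC1C(=O)O[C@H]2/C=C(/C)C3=CC(=O)[C@@](C)(C[C@@H](O[Si](C(C)C)(C(C)C)C(C)C)[C@H]12)O3.[I-] | intermediate (not isolated)
32 | α-methylene lactone 8-O-TIPS ether (4Z,6S,7R,8R,10R) | C=C1C(=O)O[C@H]2/C=C(/C)C3=CC(=O)[C@@](C)(C[C@@H](O[Si](C(C)C)(C(C)C)C(C)C)[C@H]12)O3 | intermediate
33 | 8-hydroxy α-methylene lactone (des-acyl core; 4Z,6S,7S,8R,10R) | C=C1C(=O)O[C@H]2/C=C(/C)C3=CC(=O)[C@@](C)(C[C@@H](O)[C@H]12)O3 | intermediate
34 | tert-butyl acrylate | C=CC(=O)OC(C)(C)C | starting material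
35 | acetaldehyde | CC=O | starting material
36 | tert-butyl 3-hydroxy-2-methylidenebutanoate (racemic) | CC(O)C(=C)C(=O)OC(C)(C)C | intermediate
37 | tert-butyl 3-acetoxy-2-methylidenebutanoate (racemic) | CC(OC(C)=O)C(=C)C(=O)OC(C)(C)C | intermediate (not isolated)
38 | tert-butyl (2E)-2-(acetoxymethyl)but-2-enoate | CC(C)(C)OC(=O)/C(=C/C)COC(C)=O | intermediate
39 | (2E)-2-(acetoxymethyl)but-2-enoic acid | OC(=O)/C(=C/C)COC(C)=O | intermediate
40 | (2E)-2-(acetoxymethyl)but-2-enoic 2,4,6-trichlorobenzoic anhydride | O=C(OC(=O)/C(=C/C)COC(C)=O)c1c(Cl)cc(Cl)cc1Cl | intermediate (not isolated)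
41 | CNP0176571.1: 8-O-[(2E)-2-(acetoxymethyl)but-2-enoyl] ester of 33 (4Z,6S,7S,8R,10R) | C=C1C(=O)O[C@H]2/C=C(/C)C3=CC(=O)[C@@](C)(C[C@@H](OC(=O)/C(=C/C)COC(C)=O)[C@H]12)O3 | target

Total step count: 24. Longest linear sequence: 19 steps (steps 1, 2, 4–6, 8–20, 24).

Steps most likely to fail

1. Step 18 (Ramberg–Bäcklund ring contraction). After deprotonation at C5, β-elimination of the C6 lactone oxygen (ring opening to a vinyl sulfone) may compete with episulfone closure, and displacement at the tertiary C4–Cl may be slow for one C4 epimer. Fallback, setting out from 27: aqueous KOH in dioxane first saponifies the lactone to the γ-hydroxy carboxylate, seco acid F1, whose C6 alkoxide cannot act as a leaving group. The same hydroxide medium (the classical Ramberg–Bäcklund conditions) then contracts the ring to the diene seco acid F2. Acidification with camphorsulfonic acid relactonises F2 and returns to the route at 29.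

2. Step 15 (macrocyclic thioetherification). Intermolecular S-alkylation (oligomerisation) and sluggish SN2 displacement at the β-oxygenated primary bromide may outweigh ring closure. Fallback with reversed roles, setting out from 22: KSAc in DMF displaces the bromide to give thioacetate alcohol F3, and MsCl/Et3N gives mesylate F4. K2CO3 in MeOH at high dilution then frees the primary C5 thiolate, which closes the ring by SN2 displacement (inversion) of the furanone-activated secondary mesylate at C4. This returns to the route at 25 with the same C4 configuration.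

3. Step 19 (late α-methylenation). Deprotonation at the vinylogous C6–H or elsewhere on the dienyl furanone may compete with lactone enolate formation and lead to isomerisation or aminomethylation at the wrong site. Fallback without strong base, setting out from 29: heating with tert-butoxybis(dimethylamino)methane in toluene gives the enamino lactone F5, and mild aqueous acid hydrolyses it to the α-hydroxymethylene lactone F6. Aqueous formaldehyde with K2CO3 then effects aldol addition, deformylation and β-elimination to the α-methylene lactone, returning to the route at 32.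

Further compounds
F1 | step 18 | seco acid of 27: 4-chloro sulfone with free 6-OH and C12 carboxylic acid (6R,7R,8R,10R) | CC1(Cl)S(=O)(=O)C[C@H](O)[C@@H](CC(=O)O)[C@H](O[Si](C(C)C)(C(C)C)C(C)C)C[C@@]3(C)OC1=CC3=O
F2 | step 18 | (4Z)-diene seco acid with the nine-membered oxacycle (6S,7R,8R,10R) | C/C1=C/[C@H](O)[C@@H](CC(=O)O)[C@H](O[Si](C(C)C)(C(C)C)C(C)C)C[C@@]3(C)OC1=CC3=O
F3 | step 15 | C5 thioacetate lactone with free 4-OH (4S,6R,7R,8R,10R) | CC(=O)SC[C@@H]1OC(=O)C[C@H]1[C@H](O[Si](C(C)C)(C(C)C)C(C)C)C[C@@]2(C)OC(=CC2=O)[C@H](C)O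
F4 | step 15 | C5 thioacetate lactone C4 mesylate | CC(=O)SC[C@@H]1OC(=O)C[C@H]1[C@H](O[Si](C(C)C)(C(C)C)C(C)C)C[C@@]2(C)OC(=CC2=O)[C@H](C)OS(C)(=O)=O
F5 | step 19 | 11-(dimethylaminomethylidene) lactone (enamino lactone) | CN(C)C=C1C(=O)O[C@H]2/C=C(/C)C3=CC(=O)[C@@](C)(C[C@@H](O[Si](C(C)C)(C(C)C)C(C)C)[C@H]12)O3
F6 | step 19 | 11-(hydroxymethylidene) lactone | OC=C1C(=O)O[C@H]2/C=C(/C)C3=CC(=O)[C@@](C)(C[C@@H](O[Si](C(C)C)(C(C)C)C(C)C)[C@H]12)O3
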